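Ring A is taken apart completely. Its contiguous array C7–O, C8-prenyl, C8a–O and C4a–C4, which substitution of a finished chroman reaches poorly, is written in one step from an acyclic diazomethyl enone and a prenyl-bearing siloxyalkyne: a photo-Wolff, [2+2], 4π-opening, 6π-closure cascade forms C5–C6, C6–C7, C8–C8a and C4a–C8a, puts the prenyl group between both oxygens and leaves only the C8a hydroxyl free for the later closure of ring C onto C2. The precursor is an (S,E)-diazo enone that already holds ring B with its chromene, the C3 stereocentre and C2–C4 as a silyl-protected chain; C3 comes from desymmetrising a 3-arylcyclobutanone.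

Key step: step 14

Remark: ArB = 2,2-dimethyl-5-(triisopropylsilyloxy)-2H-chromen-6-yl (ring B with its chromene, phenol silylated); the labels C2–C8a are those of the chroman core of the target.
Assumption: the antipode of the chiral phosphoric acid of step 6 that leads to the (S)-lactone is identified in a trial run on 10 (chiral HPLC, correlation with the final product) and then used.

Step 1
Reactants: 1 2,4-dihydroxybenzaldehyde; 2 3-methylbut-2-enal (prenal)
Product: 4 5-hydroxy-2,2-dimethyl-2H-chromene-6-carbaldehyde, via o-quinone methide 3 (not isolated)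
Conditions: pyridine, 120 °C
Reagents that add atoms: none
Why: Chromenylation by Knoevenagel-type condensation at the ring carbon between the two hydroxyl groups (the 2-hydroxyl stays tied to the formyl group by a hydrogen bond), dehydration to the o-quinone methide and oxa-6π electrocyclisation onto the 4-oxygen should give the angular chromene aldehyde, a much-used route to this compound.

Step 2
Reactants: 4 5-hydroxy-2,2-dimethyl-2H-chromene-6-carbaldehyde
Product: 5 2,2-dimethyl-5-(triisopropylsilyloxy)-2H-chromene-6-carbaldehyde (ArB–CHO)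
Conditions: i-Pr3SiOTf, 2,6-lutidine, CH2Cl2, 0 → 25 °C
Reagents that add atoms: triisopropylsilyl trifluoromethanesulfonate, CC(C)[Si](OS(=O)(=O)C(F)(F)F)(C(C)C)C(C)C
Why: O-Silylation of the hindered, hydrogen-bonded phenol with the reactive silyl triflate; the bulky aryl silyl ether should survive every later base, hydride and mild-acid step and falls at the end together with the C7 silyl ether.

Step 3
Reactants: 5 ArB–CHO
Product: 6 6-ethenyl-2,2-dimethyl-5-(triisopropylsilyloxy)-2H-chromene (ArB–CH=CH2)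
Conditions: Ph3PCH3Br, KOt-Bu, THF, 0 → 25 °C
Reagents that add atoms: methyltriphenylphosphonium bromide, C[P+](c1ccccc1)(c1ccccc1)c1ccccc1.[Br-]
Why: Wittig methylenation of an aromatic aldehyde with the non-stabilised ylide, to which the silyl ether and the chromene are inert.

Step 4
Reactants: 6 ArB–CH=CH2; 7 trichloroacetyl chloride
Product: 9 racemic 2,2-dichloro-3-ArB-cyclobutan-1-one, via dichloroketene 8 (not isolated)
Conditions: Zn(Cu), POCl3, Et2O, 25 °C, slow addition of 7 (1.3 equiv)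
Reagents that add atoms: none
Why: Ketene–alkene [2+2] cycloaddition of dichloroketene made in the flask, whose carbonyl carbon bonds to the unhindered terminal CH2 of the electron-rich monosubstituted styrene, while the pyran double bond (cis-disubstituted, its reacting carbon neopentylic next to CMe2) should be much slower and POCl3 ties up ZnCl2; the new centre is racemic and disappears in step 5.

Step 5
Reactants: 9 racemic 2,2-dichloro-3-ArB-cyclobutan-1-one
Product: 10 3-ArB-cyclobutan-1-one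
Conditions: Zn, AcOH, 25 °C
Reagents that add atoms: none
Why: Reductive dechlorination of an α,α-dichloroketone by zinc in acetic acid, a standard follow-up of dichloroketene cycloadditions, gives the achiral, prochiral cyclobutanone.

Step 6
Reactants: 10 3-ArB-cyclobutan-1-one
Product: 12 (4S)-4-ArB-dihydrofuran-2(3H)-one, via peroxy hemiketal 11 (not isolated)
Conditions: 3,3'-di(pyren-1-yl)-5,5',6,6',7,7',8,8'-octahydro-1,1'-binaphthalene-2,2'-diyl hydrogen phosphate (10 mol %, antipode as assumed), 30 % aq. H2O2, CHCl3, −40 °C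
Reagents that add atoms: hydrogen peroxide, OO
Why: Catalytic asymmetric Baeyer–Villiger oxidation as a desymmetrisation: in the peroxy hemiketal held by the chiral phosphate one of the two enantiotopic ring CH2 groups migrates preferentially, which sets C3 as (S), and aqueous H2O2 without a peracid should spare the chromene double bond.

Step 7
Reactants: 12 (4S)-4-ArB-dihydrofuran-2(3H)-one
Product: 13 (3S)-3-ArB-4-hydroxy-N-methoxy-N-methylbutanamide
Conditions: MeNH(OMe)·HCl, i-PrMgCl, THF, −20 → 0 °C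
Reagents that add atoms: N,O-dimethylhydroxylamine hydrochloride, CNOC.Cl
Why: Aminolysis of the lactone by the magnesium amide opens the ring to the Weinreb amide and frees the C2 hydroxyl without touching C3 (β to the carbonyl, not enolisable).

Step 8
Reactants: 13 (3S)-3-ArB-4-hydroxy-N-methoxy-N-methylbutanamide
Product: 14 (3S)-3-ArB-4-(tert-butyldimethylsilyloxy)-N-methoxy-N-methylbutanamide
Conditions: t-BuMe2SiCl, imidazole, CH2Cl2, 25 °C (on crude 13)
Reagents that add atoms: tert-butyldimethylsilyl chloride, CC(C)(C)[Si](C)(C)Cl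
Why: Silylation of the primary alcohol directly on the crude hydroxy amide prevents relactonisation and masks the C2 hydroxyl so that it cannot trap the ketene of step 14.

Step 9
Reactants: 14 (3S)-3-ArB-4-(tert-butyldimethylsilyloxy)-N-methoxy-N-methylbutanamide
Product: 15 (3S)-3-ArB-4-(tert-butyldimethylsilyloxy)butanal
Conditions: i-Bu2AlH, THF, −78 °C; aq. KNa tartrate
Reagents that add atoms: none
Why: Partial reduction of a Weinreb amide, which releases the aldehyde only on work-up and therefore should not over-reduce; the stereocentre is β to the new aldehyde and cannot epimerise.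

Step 10
Reactants: 15 (3S)-3-ArB-4-(tert-butyldimethylsilyloxy)butanal
Product: 16 (3E,6S)-6-ArB-7-(tert-butyldimethylsilyloxy)hept-3-en-2-one
Conditions: Ph3P=CHC(O)CH3, CH2Cl2, 40 °C
Reagents that add atoms: 1-(triphenylphosphoranylidene)propan-2-one, CC(=O)C=P(c1ccccc1)(c1ccccc1)c1ccccc1
Why: Wittig olefination with the stabilised acetonyl ylide should give the (E)-enone under neutral conditions.

Step 11
Reactants: 16 (3E,6S)-6-ArB-7-(tert-butyldimethylsilyloxy)hept-3-en-2-one
Product: 18 (3E,6S)-6-ArB-7-(tert-butyldimethylsilyloxy)-1-diazohept-3-en-2-one, via trifluoroacetyl diketone 17 (not isolated)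
Conditions: LiN(SiMe3)2, THF, −78 °C; CF3CO2CH2CF3; then MeSO2N3, Et3N, H2O, MeCN, 25 °C
Reagents that add atoms: methanesulfonyl azide, CS(=O)(=O)N=[N+]=[N-] (supplies N2); 2,2,2-trifluoroethyl trifluoroacetate, O=C(OCC(F)(F)F)C(F)(F)F (its trifluoroacetyl group is held only by 17 and leaves again)
Why: Detrifluoroacetylative diazo transfer: kinetic deprotonation at the methyl group and Claisen acylation activate the ketone as 17, which accepts the diazo group from the sulfonyl azide and loses the trifluoroacetyl group, the established route to diazomethyl enones because acylation of diazomethane fails with enones (dipolar addition).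

Step 12
Reactants: 19 4-methylpent-3-enoic acid
Product: 20 ethyl 4-methylpent-3-enoate
Conditions: EtI, K2CO3, DMF, 25 °C
Reagents that add atoms: iodoethane, CCI
Why: O-Alkylation of the carboxylate avoids the strong acid of a Fischer esterification, which could lactonise or conjugate the β,γ-unsaturated acid.

Step 13
Reactants: 20 ethyl 4-methylpent-3-enoate
Product: 23 triisopropyl[(5-methylhex-4-en-1-yn-1-yl)oxy]silane, via dibromo enolate 21 (not isolated), via lithium ynolate 22 (not isolated)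
Conditions: CH2Br2, lithium 2,2,6,6-tetramethylpiperidide, THF, −78 °C; 20; LiN(SiMe3)2; n-BuLi, −78 → 25 °C; i-Pr3SiCl, −78 → 0 °C
Reagents that add atoms: dibromomethane, BrCBr; triisopropylsilyl chloride, CC(C)[Si](Cl)(C(C)C)C(C)C
Why: Kowalski ester homologation stopped at the ynolate: LiCHBr2 adds to the ester (added to the preformed carbenoid at −78 °C so that addition outruns enolisation of the allylic α-CH2), bromine–lithium exchange on 21 triggers 1,2-migration of the allylic group to the carbenoid carbon, and the bulky silyl chloride traps ynolate 22 on oxygen.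

Step 14
Reactants: 18 (3E,6S)-6-ArB-7-(tert-butyldimethylsilyloxy)-1-diazohept-3-en-2-one; 23 triisopropyl[(5-methylhex-4-en-1-yn-1-yl)oxy]silane
Product: 28 6-[(2S)-2-ArB-3-(tert-butyldimethylsilyloxy)propyl]-2-(3-methylbut-2-en-1-yl)-3-(triisopropylsilyloxy)phenol, via vinylketene 24 (not isolated), via vinylcyclobutenone 25 (not isolated), via dienylketene 26 (not isolated), via cyclohexadienone 27 (not isolated)
Conditions: hν (LEDs, 405–440 nm), 23 (1.5 equiv), ClCH2CH2Cl (0.05 M, degassed), 25 °C; then 80 °C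
Reagents that add atoms: none
Why: Light absorbed in the long-wavelength band of the diazo enone, where the photochromic 2H-chromene is transparent, expels N2 with 1,2-shift of the alkenyl group (photo-Wolff, C5–C6) to vinylketene 24, whose carbonyl carbon is attacked by the nucleophilic, prenyl-bearing carbon of 23 in a [2+2] cycloaddition (C8–C8a, then C6–C7) to give 25. At 80 °C 25 opens reversibly by conrotatory 4π ring opening to dienylketene 26, and the isomer with the alkenyl group turned towards the ketene closes ring A by a thermal disrotatory 6π electrocyclisation (C4a–C8a) to 27, which tautomerises irreversibly to the phenol. The closest known reaction type is the Danheiser benzannulation in its photochemical diazo ketone variant with siloxyalkynes. No lasting stereocentre is formed (the sp3 centres of 25 and 27 are transient), and C3, separated from the reacting enone by C4, cannot epimerise. The step needs regioselectivity in the ketene–alkyne union, and the polarisation of the siloxyalkyne secures it, so that the prenyl group ends at C8 between the C7 silyl ether and the new free C8a hydroxyl. Chemoselectivity rests on the silyl-masked C2 hydroxyl, which cannot add to the ketene, and on the excess of alkyne, which outruns acylation of the hindered product phenol.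

Step 15
Reactants: 28 6-[(2S)-2-ArB-3-(tert-butyldimethylsilyloxy)propyl]-2-(3-methylbut-2-en-1-yl)-3-(triisopropylsilyloxy)phenol
Product: 29 6-[(2S)-2-ArB-3-hydroxypropyl]-2-(3-methylbut-2-en-1-yl)-3-(triisopropylsilyloxy)phenol
Conditions: camphor-10-sulfonic acid (10 mol %), MeOH–CH2Cl2 (1:1), 0 °C
Reagents that add atoms: none
Why: Acid-catalysed methanolysis cleaves the primary alkyl silyl ether far faster than the two bulky aryl silyl ethers, and catalytic acid at 0 °C should neither cyclise the prenyl phenol nor attack the chromene.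

Step 16
Reactants: 29 6-[(2S)-2-ArB-3-hydroxypropyl]-2-(3-methylbut-2-en-1-yl)-3-(triisopropylsilyloxy)phenol
Product: 30 (3S)-3-ArB-8-(3-methylbut-2-en-1-yl)-7-(triisopropylsilyloxy)chromane
Conditions: PPh3, diisopropyl azodicarboxylate, THF, 0 → 25 °C
Reagents that add atoms: none
Why: Intramolecular Mitsunobu etherification (6-exo-tet) joins the activated primary C2 to the only free phenol, the C8a hydroxyl, while the ring B oxygen is still silylated and cannot form a dihydrobenzofuran; C2 is not stereogenic and C3 is untouched.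

Step 17
Reactants: 30 (3S)-3-ArB-8-(3-methylbut-2-en-1-yl)-7-(triisopropylsilyloxy)chromane
Product: 31 (3S)-3-(5-hydroxy-2,2-dimethyl-2H-chromen-6-yl)-8-(3-methylbut-2-en-1-yl)chroman-7-ol (target)
Conditions: Bu4NF, AcOH, THF, 0 °C
Reagents that add atoms: none
Why: Fluoride-induced desilylation removes both aryl silyl ethers in one operation, and the acetic acid buffer keeps the electron-rich phenols protonated and protected from base-promoted oxidation.

Compound list
1 | 2,4-dihydroxybenzaldehyde | O=Cc1ccc(O)cc1O | starting material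
2 | 3-methylbut-2-enal (prenal) | CC(C)=CC=O | starting material
3 | 2-hydroxy-3-(3-methylbut-2-enylidene)-4-oxocyclohexa-1,5-diene-1-carbaldehyde (o-quinone methide) | O=CC1=C(O)C(=CC=C(C)C)C(=O)C=C1 | intermediate
4 | 5-hydroxy-2,2-dimethyl-2H-chromene-6-carbaldehyde | O=Cc1ccc2c(c1O)C=CC(C)(C)O2 | intermediate
5 | 2,2-dimethyl-5-(triisopropylsilyloxy)-2H-chromene-6-carbaldehyde | O=Cc1ccc2c(c1O[Si](C(C)C)(C(C)C)C(C)C)C=CC(C)(C)O2 | intermediate
6 | 6-ethenyl-2,2-dimethyl-5-(triisopropylsilyloxy)-2H-chromene | C=Cc1ccc2c(c1O[Si](C(C)C)(C(C)C)C(C)C)C=CC(C)(C)O2 | intermediate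
7 | trichloroacetyl chloride | ClC(=O)C(Cl)(Cl)Cl | starting material
8 | dichloroketene | O=C=C(Cl)Cl | intermediate
9 | racemic 2,2-dichloro-3-ArB-cyclobutan-1-one | O=C1CC(c2ccc3c(c2O[Si](C(C)C)(C(C)C)C(C)C)C=CC(C)(C)O3)C1(Cl)Cl | intermediate
10 | 3-ArB-cyclobutan-1-one | O=C1CC(c2ccc3c(c2O[Si](C(C)C)(C(C)C)C(C)C)C=CC(C)(C)O3)C1 | intermediate
11 | 1-hydroperoxy-3-ArB-cyclobutan-1-ol (peroxy hemiketal) | OOC1(O)CC(c2ccc3c(c2O[Si](C(C)C)(C(C)C)C(C)C)C=CC(C)(C)O3)C1 | intermediate
12 | (4S)-4-ArB-dihydrofuran-2(3H)-one | O=C1C[C@@H](c2ccc3c(c2O[Si](C(C)C)(C(C)C)C(C)C)C=CC(C)(C)O3)CO1 | intermediate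
13 | (3S)-3-ArB-4-hydroxy-N-methoxy-N-methylbutanamide | CON(C)C(=O)C[C@@H](c1ccc2c(c1O[Si](C(C)C)(C(C)C)C(C)C)C=CC(C)(C)O2)CO | intermediate
14 | (3S)-3-ArB-4-(tert-butyldimethylsilyloxy)-N-methoxy-N-methylbutanamide | CON(C)C(=O)C[C@@H](c1ccc2c(c1O[Si](C(C)C)(C(C)C)C(C)C)C=CC(C)(C)O2)CO[Si](C)(C)C(C)(C)C | intermediate
15 | (3S)-3-ArB-4-(tert-butyldimethylsilyloxy)butanal | O=CC[C@@H](c1ccc2c(c1O[Si](C(C)C)(C(C)C)C(C)C)C=CC(C)(C)O2)CO[Si](C)(C)C(C)(C)C | intermediate
16 | (3E,6S)-6-ArB-7-(tert-butyldimethylsilyloxy)hept-3-en-2-one | CC(=O)/C=C/C[C@@H](c1ccc2c(c1O[Si](C(C)C)(C(C)C)C(C)C)C=CC(C)(C)O2)CO[Si](C)(C)C(C)(C)C | intermediate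
17 | (5E,8S)-8-ArB-9-(tert-butyldimethylsilyloxy)-1,1,1-trifluoronon-5-ene-2,4-dione | O=C(CC(=O)C(F)(F)F)/C=C/C[C@@H](c1ccc2c(c1O[Si](C(C)C)(C(C)C)C(C)C)C=CC(C)(C)O2)CO[Si](C)(C)C(C)(C)C | intermediate
18 | (3E,6S)-6-ArB-7-(tert-butyldimethylsilyloxy)-1-diazohept-3-en-2-one | [N-]=[N+]=CC(=O)/C=C/C[C@@H](c1ccc2c(c1O[Si](C(C)C)(C(C)C)C(C)C)C=CC(C)(C)O2)CO[Si](C)(C)C(C)(C)C | intermediate
19 | 4-methylpent-3-enoic acid | CC(C)=CCC(=O)O | starting material
20 | ethyl 4-methylpent-3-enoate | CCOC(=O)CC=C(C)C | intermediate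
21 | lithium 1,1-dibromo-5-methylhexa-1,4-dien-2-olate | [Li+].[O-]C(CC=C(C)C)=C(Br)Br | intermediate
22 | lithium 5-methylhex-4-en-1-yn-1-olate | [Li+].[O-]C#CCC=C(C)C | intermediate
23 | triisopropyl[(5-methylhex-4-en-1-yn-1-yl)oxy]silane | CC(C)=CCC#CO[Si](C(C)C)(C(C)C)C(C)C | intermediate
24 | (3E,6S)-6-ArB-7-(tert-butyldimethylsilyloxy)hepta-1,3-dien-1-one (vinylketene) | O=C=C/C=C/C[C@@H](c1ccc2c(c1O[Si](C(C)C)(C(C)C)C(C)C)C=CC(C)(C)O2)CO[Si](C)(C)C(C)(C)C | intermediate
25 | 4-[(1E,4S)-4-ArB-5-(tert-butyldimethylsilyloxy)pent-1-en-1-yl]-2-(3-methylbut-2-en-1-yl)-3-(triisopropylsilyloxy)cyclobut-2-en-1-one (both configurations at the ring sp3 carbon) | O=C1C(CC=C(C)C)=C(O[Si](C(C)C)(C(C)C)C(C)C)C1/C=C/C[C@@H](c1ccc2c(c1O[Si](C(C)C)(C(C)C)C(C)C)C=CC(C)(C)O2)CO[Si](C)(C)C(C)(C)C | intermediate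
26 | (3E,5E,8S)-8-ArB-9-(tert-butyldimethylsilyloxy)-2-(3-methylbut-2-en-1-yl)-3-(triisopropylsilyloxy)nona-1,3,5-trien-1-one (dienylketene, ketene carbon and C5 cis about C3=C4) | O=C=C(CC=C(C)C)/C(O[Si](C(C)C)(C(C)C)C(C)C)=C\C=C\C[C@@H](c1ccc2c(c1O[Si](C(C)C)(C(C)C)C(C)C)C=CC(C)(C)O2)CO[Si](C)(C)C(C)(C)C | intermediate
27 | 6-[(2S)-2-ArB-3-(tert-butyldimethylsilyloxy)propyl]-2-(3-methylbut-2-en-1-yl)-3-(triisopropylsilyloxy)cyclohexa-2,4-dien-1-one (both configurations at C6) | O=C1C(CC=C(C)C)=C(O[Si](C(C)C)(C(C)C)C(C)C)C=CC1C[C@@H](c1ccc2c(c1O[Si](C(C)C)(C(C)C)C(C)C)C=CC(C)(C)O2)CO[Si](C)(C)C(C)(C)C | intermediate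
28 | 6-[(2S)-2-ArB-3-(tert-butyldimethylsilyloxy)propyl]-2-(3-methylbut-2-en-1-yl)-3-(triisopropylsilyloxy)phenol | CC(C)=CCc1c(O[Si](C(C)C)(C(C)C)C(C)C)ccc(C[C@@H](c2ccc3c(c2O[Si](C(C)C)(C(C)C)C(C)C)C=CC(C)(C)O3)CO[Si](C)(C)C(C)(C)C)c1O | intermediate
29 | 6-[(2S)-2-ArB-3-hydroxypropyl]-2-(3-methylbut-2-en-1-yl)-3-(triisopropylsilyloxy)phenol | CC(C)=CCc1c(O[Si](C(C)C)(C(C)C)C(C)C)ccc(C[C@@H](c2ccc3c(c2O[Si](C(C)C)(C(C)C)C(C)C)C=CC(C)(C)O3)CO)c1O | intermediate
30 | (3S)-3-ArB-8-(3-methylbut-2-en-1-yl)-7-(triisopropylsilyloxy)chromane | CC(C)=CCc1c(O[Si](C(C)C)(C(C)C)C(C)C)ccc2c1OC[C@H](c1ccc3c(c1O[Si](C(C)C)(C(C)C)C(C)C)C=CC(C)(C)O3)C2 | intermediate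
31 | (3S)-3-(5-hydroxy-2,2-dimethyl-2H-chromen-6-yl)-8-(3-methylbut-2-en-1-yl)chroman-7-ol (CNP0263294.1) | CC(C)=CCc1c(O)ccc2c1OC[C@H](c1ccc3c(c1O)C=CC(C)(C)O3)C2 | target

Total step count: 17 (steps 1–11 ring B, stereocentre and diazo enone; steps 12–13 alkyne; steps 14–17 annulation and endgame).
Longest linear sequence: 15 steps (steps 1–11, then 14–17).

Steps most likely to fail

1. Step 14. The photogenerated ketene may not be captured cleanly: it can dimerise or acylate the newly formed phenol, and light below about 350 nm would open the chromene ring. Fallback, setting out from aldehyde 15 and coming back at phenol 28: the same vinylketene type is made thermally. Wittig reaction of 15 with the ylide of (2-carboxyethyl)triphenylphosphonium bromide (2 equiv NaN(SiMe3)2, THF, −78 → 25 °C) should give (3Z,6S)-6-ArB-7-(tert-butyldimethylsilyloxy)hept-3-enoic acid F1. 1-Chloro-N,N,2-trimethylprop-1-en-1-amine (CH2Cl2, 0 °C, neutral) converts it into the acid chloride F2. Slow addition of F2 to Et3N and alkyne 23 in toluene (25 → 80 °C) dehydrochlorinates it to the (Z)-vinylketene F3. The same [2+2], 4π, 6π sequence then runs without light through the (Z)-alkenyl cyclobutenone F4 and the dienylketene F5 to dienone 27 and phenol 28.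

2. Step 6. Discrimination between the two enantiotopic migrating CH2 groups may be weak next to the bulky ortho-silyloxy aryl group, leaving the lactone short of enantiopurity. Fallback, setting out from cyclobutanone 10 and coming back at lactone 12: resolution replaces asymmetric catalysis. Oxidation with diphenyl hydrogen phosphate (10 mol %) and 30 % aq. H2O2 in CHCl3 at 0 °C, again through 11, gives the racemic lactone F6. Preparative chromatography on a chiral stationary phase (supercritical CO2/MeOH) separates it into (S)-lactone 12 and the (R)-lactone F7, which is set aside.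

3. Step 4. Chemoselectivity may be lost through cycloaddition at the pyran double bond, or zinc salts may polymerise the electron-rich styrene. Fallback, setting out from aldehyde 5 and coming back at lactone 12 (it bypasses steps 3–6): a chiral auxiliary sets C3.
 - Doebner condensation of 5 with malonic acid (pyridine, cat. piperidine, 90 °C) gives, through the arylidenemalonic acid F8, the (E)-3-ArB-acrylic acid F9.
 - The mixed pivalic anhydride F10 (t-BuCOCl, Et3N, THF, −20 °C) acylates (S)-4-phenyl-1,3-oxazolidin-2-one (LiCl) to the imide F11.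
 - CuBr·SMe2-mediated conjugate addition of [(isopropoxydimethylsilyl)methyl]magnesium chloride, a hydroxymethyl anion equivalent, to the chelated syn-s-cis imide from the face opposite the phenyl group should give the (3S)-adduct F12, purified from its diastereomer by chromatography.
 - Fluoride-free Tamao oxidation (30 % H2O2, KHCO3, THF–MeOH, 25–40 °C; the aryl silyl ether is kept) gives the hydroxy imide F13, which lactonises in the flask with release of the auxiliary to give 12.

Further compounds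
F1 | step 14 | (3Z,6S)-6-ArB-7-(tert-butyldimethylsilyloxy)hept-3-enoic acid | OC(=O)C/C=C\C[C@@H](c1ccc2c(c1O[Si](C(C)C)(C(C)C)C(C)C)C=CC(C)(C)O2)CO[Si](C)(C)C(C)(C)C
F2 | step 14 | (3Z,6S)-6-ArB-7-(tert-butyldimethylsilyloxy)hept-3-enoyl chloride | ClC(=O)C/C=C\C[C@@H](c1ccc2c(c1O[Si](C(C)C)(C(C)C)C(C)C)C=CC(C)(C)O2)CO[Si](C)(C)C(C)(C)C
F3 | step 14 | (3Z,6S)-6-ArB-7-(tert-butyldimethylsilyloxy)hepta-1,3-dien-1-one (vinylketene, not isolated) | O=C=C/C=C\C[C@@H](c1ccc2c(c1O[Si](C(C)C)(C(C)C)C(C)C)C=CC(C)(C)O2)CO[Si](C)(C)C(C)(C)C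
F4 | step 14 | 4-[(1Z,4S)-4-ArB-5-(tert-butyldimethylsilyloxy)pent-1-en-1-yl]-2-(3-methylbut-2-en-1-yl)-3-(triisopropylsilyloxy)cyclobut-2-en-1-one (not isolated) | O=C1C(CC=C(C)C)=C(O[Si](C(C)C)(C(C)C)C(C)C)C1/C=C\C[C@@H](c1ccc2c(c1O[Si](C(C)C)(C(C)C)C(C)C)C=CC(C)(C)O2)CO[Si](C)(C)C(C)(C)C
F5 | step 14 | (3E,5Z,8S)-8-ArB-9-(tert-butyldimethylsilyloxy)-2-(3-methylbut-2-en-1-yl)-3-(triisopropylsilyloxy)nona-1,3,5-trien-1-one (not isolated) | O=C=C(CC=C(C)C)/C(O[Si](C(C)C)(C(C)C)C(C)C)=C\C=C/C[C@@H](c1ccc2c(c1O[Si](C(C)C)(C(C)C)C(C)C)C=CC(C)(C)O2)CO[Si](C)(C)C(C)(C)C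
F6 | step 6 | racemic 4-ArB-dihydrofuran-2(3H)-one | O=C1CC(c2ccc3c(c2O[Si](C(C)C)(C(C)C)C(C)C)C=CC(C)(C)O3)CO1
F7 | step 6 | (4R)-4-ArB-dihydrofuran-2(3H)-one | O=C1C[C@H](c2ccc3c(c2O[Si](C(C)C)(C(C)C)C(C)C)C=CC(C)(C)O3)CO1
F8 | step 4 | 2-(ArB-methylidene)propanedioic acid (not isolated) | OC(=O)C(=Cc1ccc2c(c1O[Si](C(C)C)(C(C)C)C(C)C)C=CC(C)(C)O2)C(=O)O
F9 | step 4 | (2E)-3-ArB-prop-2-enoic acid | OC(=O)/C=C/c1ccc2c(c1O[Si](C(C)C)(C(C)C)C(C)C)C=CC(C)(C)O2
F10 | step 4 | (2E)-3-ArB-prop-2-enoic 2,2-dimethylpropanoic anhydride (not isolated) | CC(C)(C)C(=O)OC(=O)/C=C/c1ccc2c(c1O[Si](C(C)C)(C(C)C)C(C)C)C=CC(C)(C)O2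
F11 | step 4 | (4S)-3-[(2E)-3-ArB-prop-2-enoyl]-4-phenyl-1,3-oxazolidin-2-one | O=C(/C=C/c1ccc2c(c1O[Si](C(C)C)(C(C)C)C(C)C)C=CC(C)(C)O2)N1C(=O)OC[C@@H]1c1ccccc1
F12 | step 4 | (4S)-3-[(3S)-3-ArB-4-(isopropoxydimethylsilyl)butanoyl]-4-phenyl-1,3-oxazolidin-2-one | O=C(C[C@@H](c1ccc2c(c1O[Si](C(C)C)(C(C)C)C(C)C)C=CC(C)(C)O2)C[Si](C)(C)OC(C)C)N1C(=O)OC[C@@H]1c1ccccc1
F13 | step 4 | (4S)-3-[(3S)-3-ArB-4-hydroxybutanoyl]-4-phenyl-1,3-oxazolidin-2-one (not isolated) | O=C(C[C@@H](c1ccc2c(c1O[Si](C(C)C)(C(C)C)C(C)C)C=CC(C)(C)O2)CO)N1C(=O)OC[C@@H]1c1ccccc1
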